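If target leaves a flask at a steady pace, you can freeze that pace into one number and read the flask from it, so begin with what is charged, what was read and what is asked.

| setting | violet | teal | blue | flask |
|---|---|---|---|---|
| solid substrate | 0.72 M | 0.72 M | 0.72 M | 0.72 M |
| reagent | 0.35 equiv | 0.52 equiv | 0.70 equiv | 0.700 equiv |
| capture agent | 0.0144 M | 0.0144 M | 0.022 M | 0.0144 M |
| free catalyst | 2 mol% | 2 mol% | 2 mol% | 2 mol% |
| remark | run made earlier | run made earlier | run made earlier |  |
| time |  |  |  | 15 h |

| run | time / h | target / % | starting material / % |
|---|---|---|---|
| violet | 1.33 | 0 | 3.6 |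
| violet | 4.00 | 1.7 | 5.8 |
| violet | 6.00 | 2.1 | 5.9 |
| violet | 10.0 | 4.5 | 5.7 |
| violet | 15.0 | 6.9 | 5.3 |
| violet | 20.0 | 8.8 | 5.6 |
| teal | 1.33 | 0.2 | 4.3 |
| teal | 4.00 | 1.2 | 5.4 |
| teal | 6.00 | 2.0 | 5.5 |
| teal | 10.0 | 3.3 | 5.2 |
| teal | 15.0 | 7.0 | 7.0 |
| teal | 20.0 | 9.0 | 5.1 |
| blue | 4.00 | 1.6 | 6.2 |
| blue | 8.00 | 4.5 | 5.3 |
| blue | 10.0 | 4.4 | 4.8 |
| blue | 15.0 | 7.2 | 5.6 |
| blue | 20.0 | 8.7 | 5.5 |

(standard deviation of a reading: 0.5 percentage points)

- as a solid, counted per litre of solution: solid substrate
- at the start none of the solid substrate is in solution
- starting material is what solid substrate becomes in solution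
- starting material means what is dissolved; the solid is not counted in it

1. amount of target at 15 h, in percent of the solid substrate charged
2. concentration of starting material in solution at 15 h, in percent of saturation

My first guess takes the earlier runs, which average 8.83% target at 20.0 h, and scales this to 15 h, which gives 6.62%. The objection is that a line through zero ignores the slow start, for the violet run shows 0% at 1.33 h. So take the pace from 4.00 h, where the runs average 1.50%, and divide it by the 2 mol% of catalyst, which gives the turnover frequency, the turnovers per hour of each catalyst charged, 0.229 /h, after a delay of 0.727 h.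

But does the reagent change this? The violet run with 0.35 equiv gives 8.8% at 20.0 h and the blue run with 0.70 equiv and more capture agent gives 8.7%, a gap inside the scatter of 0.5 percentage points, but those two runs differ in two settings, and this flask pairs the reagent of the blue run with the capture agent of the violet run, a pairing none of the earlier runs shows, so carrying the line over to it is an assumption. The line then gives 6.54%, while the readings at 15 h average 7.03%; I commit to the middle, 6.78%. A level of starting material that holds while target forms means that solid is still dissolving, so the solution should stand below saturation, by a margin these readings show only softly.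

The forecast says 6.8% and 92% of saturation: “Target grows almost linearly at about 0.46 %/h after a slight early lag.”

The simulation gives 6.86% of target and 88.3% of saturation, with starting material at 5.58% after 7.50 h and 5.64% after 15.0 h.

    starting material + free catalyst → catalyst intermediate A (k = 0.00267 /M/s)
    reagent + catalyst intermediate A ⇌ catalyst intermediate B (K = 1.70 /M, k = 0.0249 /M/s)
    catalyst intermediate B → catalyst intermediate C (k = 0.0282 /s)
    catalyst intermediate C ⇌ by-product + catalyst intermediate D (K = 0.713 M, k = 3.04 × 10⁻⁴ /s)
    catalyst intermediate D ⇌ free catalyst + target (K = 0.780 M, k = 0.0829 /s)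
    solid substrate ⇌ starting material, rate k6*(cs6 - [starting material]) while solid is left; crystals form when [starting material] > cs6 (solubility = 46.0 mM, k = 1.91 × 10⁻⁴ /s)
    catalyst intermediate A + capture agent → trapped intermediate (k = 0.00879 /M/s)

The frozen turnover frequency with its delay gave 6.54% on this flask, 0.32 points under the simulation. Left until 60.0 h, the same flask comes out by that number at 27.2%, and the simulation holds 26.1% of target.

The readings are calculated with constants of no real substance; noise was put on by code.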